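A charge of 60.0 mM of J on 20 mM of L looks like enough to carry every L through to E, but that sum counts moles, not time.

    L + J → Q + G (k1 = 0.0043 M⁻¹ s⁻¹)
    J + Q → X + G (k2 = 0.0019 M⁻¹ s⁻¹)
    J + X → E + G (k3 = 0.0046 M⁻¹ s⁻¹)
    L + E ⇌ L.E, settled at all times (K4 = 15 M⁻¹)
    Z ⇌ E, rate k5*(cs5 - [E]) while solid is left; crystals form when [E] > cs5 (cs5 = 2.7 mM, k5 = 0.0063 s⁻¹)

the same everywhere: time 2.0 h

| flask | L | J | remark |
|---|---|---|---|
| east | 20 mM | 60.0 mM (fed, over 80 min) | all else is in the flask from the start; the feed brings no volume worth counting |
| west | 20 mM (in portions, 5, over 80 min) | 60.0 mM | first portion at the start, last at 80 min |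
| north | 20 mM (fed, over 80 min) | 60.0 mM | all else is in the flask from the start; the feed brings no volume worth counting |
| north-west | 20 mM | 60.0 mM | everything together at the start |

- which flask leads in share of E in E plus X ("all alike" within 1.5 percentage points) (east / west / north / north-west / all alike)
- share of E in E plus X at the end, east
- share of E in E plus X at the end, west
- share of E in E plus X at the end, north
- share of E in E plus X at the end, north-west

- a species is counted by the L in it: one L.E counts as two
- amounts and yields of E count L.E and Z too
- given per volume of solution although it is solid: Z
- in an amount of E, one L.E counts as one E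
- run time (east): 2.0 h

[J] stands in the rate of all three additions, so L, Q and X run on a common clock, the time integral of [J], and on it each addition is pseudo-first-order. My own reckoning keeps a ledger of L for north-west. A first guess spends 20 mM of J, which puts mean [J], taken halfway between the ends, at 50.0 mM and k3 times that mean times the time at 1.66. That ledger spends 23.3 mM of J, so the corrected figure is 1.60, the exposure: k3 times mean [J] times the time.

At that exposure the books of north-west read L 22.4%, Q 52.4%, X 14.5%, and E takes the remainder, 10.8%. Q costs one J, X two and E three, so the J spent in north-west is 22.8 mM, and the books close near the 23.3 mM assumed. E in north-west, reckoned at 2.16 mM, lies below the solubility of 2.7 mM, so crystals get no entry in this ledger; L.E is left out. The share of E in E plus X in north-west comes to 42.7%. Dosing over 80 min in east, west and north delays the average arrival of the dosed species by half that time, which cuts the charged J-time per L to 0.667 of north-west's, so north-west should lead; the ledger goes no further.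

The forecast names north-west, with 30.5% for east, 36% for west, 34% for north and 41% for north-west, on the ground that “the all-at-once flask gives the largest exposure”. Its 41% for north-west lies below the 42.7% of the ledger.

The flask gives 31.5% in east, 37.3% in west, 35.6% in north and 41.9% in north-west, so north-west leads.

North-west's J left, 63.0% of its charge, puts the exposure at 1.62, beside the 1.60 reckoned. The neighbour like north-west but with 24 mM of J forms 9.97 mM of G, so its exposure is 0.630, less than 1.60. The same ledger gives L 55.5%, Q 38.7%, X 4.69% and a share of 19.1%. That flask reads L 56.5%, Q 37.9% and a share of 18.6%.

The constants used here come from no measurement; the result is computed.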